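**Retrosynthetic overview**

1. Neovibsanin I ⇐ silyl removal and (E)-enol esterification of a C7 acetaldehyde arm; the acetonyl-dihydrofuran (ring B) ⇐ lactol + acetonylidene ylide (Wittig/oxa-Michael) ⇐ fused butenolide.
2. C6 quaternary centre ⇐ light-driven cobalt-hydride/nickel hydroalkylation of a 6-methylidene group with homoprenyl bromide (key C–C bond).
3. Cyclohexene (ring A) ⇐ type-two carbonyl-ene closure of a 4-formylbutenolide onto an isopropenyl group.
4. Butenolide ⇐ ester-enolate aldol condensation with 2,2-dimethyl-1,3-dioxan-5-one, then lactonisation.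
5. Ester/acetal-differentiated 3-isopropenylglutarate unit ⇐ oxidative excision of C2 of (S)-carvone; its C5 becomes C7 and steers C4, C6 and C1. Ring order: B (as butenolide), then A, then B reduced and alkylated to the dihydrofuran.

Assumption: the dioxanone, the bromide, the ylide and the anhydride are bought as catalogue compounds; positions in the text follow 2-benzofuran numbering (C1 acetonyl carbon, C3 OCH2, C4 carbinol, C6 quaternary carbon, C7 side-chain carbon).

**Route**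

Step 1
Reactants: 1 (5S)-2-methyl-5-(prop-1-en-2-yl)cyclohex-2-en-1-one [(S)-carvone]
Product: 2 (1S,4S,6S)-1-methyl-4-(prop-1-en-2-yl)-7-oxabicyclo[4.1.0]heptan-2-one
Conditions: H2O2 (30% aq.), NaOH (cat.), MeOH, 0 °C
Reagents that add atoms: hydrogen peroxide, OO
Why: Weitz–Scheffer nucleophilic epoxidation attacks only the electron-poor enone alkene, anti to the isopropenyl group, so the bought stereocentre and the isopropenyl alkene are untouched.

Step 2
Reactants: 2 (1S,4S,6S)-1-methyl-4-(prop-1-en-2-yl)-7-oxabicyclo[4.1.0]heptan-2-one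
Product: 4 methyl (3S)-5,5-dimethoxy-3-(prop-1-en-2-yl)pentanoate, via aldehyde acid 3 (not isolated)
Conditions: H5IO6, THF–H2O, 0 °C to rt; then HC(OMe)3, MeOH, TsOH (cat.), 40 °C
Reagents that add atoms: water, O; methanol, CO; trimethyl orthoformate, COC(OC)OC
Why: Periodic acid opens the keto-epoxide to the glycol, cleaves it (Malaprade cleavage) and then cleaves the resulting 1,2-diketone, so C2 and its methyl leave as acetic acid, and acidic methanol/orthoformate turns the acid arm into the ester and the aldehyde arm into the acetal (Fischer esterification/acetalisation); the stereocentre is β to both carbonyls and cannot epimerise.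

Step 3
Reactants: 4 methyl (3S)-5,5-dimethoxy-3-(prop-1-en-2-yl)pentanoate; 5 2,2-dimethyl-1,3-dioxan-5-one
Product: 8 methyl (3R)-2-(2,2-dimethyl-1,3-dioxan-5-ylidene)-5,5-dimethoxy-3-(prop-1-en-2-yl)pentanoate, via aldol adduct 6 (not isolated), via tertiary mesylate 7 (not isolated)
Conditions: LiN(i-Pr)2, THF, −78 °C; 5; MsCl, −78 to 0 °C; DBU, rt
Reagents that add atoms: 2,2-dimethyl-1,3-dioxan-5-one (5), CC1(C)OCC(=O)CO1
Why: Ester-enolate aldol addition to the ketone followed by mesylation and E1cB elimination (one-pot aldol condensation) gives the conjugated tetrasubstituted alkylidene ester, and C2 becomes sp2 so no new stereocentre remains.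

Step 4
Reactants: 8 methyl (3R)-2-(2,2-dimethyl-1,3-dioxan-5-ylidene)-5,5-dimethoxy-3-(prop-1-en-2-yl)pentanoate
Product: 10 3-[(3R)-1,1-dimethoxy-4-methylpent-4-en-3-yl]-4-(hydroxymethyl)furan-2(5H)-one, via diol ester 9 (not isolated)
Conditions: TsOH·H2O (cat.), MeOH, rt
Reagents that add atoms: none
Why: Acid-catalysed transacetalisation frees two equivalent hydroxymethyl groups and the one cis to the ester lactonises to the butenolide (ring B), while the dimethyl acetal is inert in methanol.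

Step 5
Reactants: 10 3-[(3R)-1,1-dimethoxy-4-methylpent-4-en-3-yl]-4-(hydroxymethyl)furan-2(5H)-one
Product: 11 4-[(3R)-1,1-dimethoxy-4-methylpent-4-en-3-yl]-5-oxo-2,5-dihydrofuran-3-carbaldehyde
Conditions: Dess–Martin periodinane, pyridine, CH2Cl2, 0 °C to rt
Reagents that add atoms: none
Why: Dess–Martin oxidation converts the primary allylic alcohol to the aldehyde without touching the acetal, the lactone or the alkenes.

Step 6
Reactants: 11 4-[(3R)-1,1-dimethoxy-4-methylpent-4-en-3-yl]-5-oxo-2,5-dihydrofuran-3-carbaldehyde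
Product: 12 (4R,7R)-7-(2,2-dimethoxyethyl)-4-hydroxy-6-methylidene-4,5,6,7-tetrahydro-2-benzofuran-1(3H)-one
Conditions: Me2AlCl, CH2Cl2, −78 °C
Reagents that add atoms: none
Why: The Lewis-acid-promoted type-two intramolecular carbonyl-ene reaction closes ring A through a chair-like transition state with the complexed carbonyl oxygen axial, and the C7 arm sits pseudoaxial to avoid allylic strain with the lactone carbonyl and the isopropenyl methyl, so the new C4 hydroxyl forms trans to the arm (4R).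

Step 7
Reactants: 12 (4R,7R)-7-(2,2-dimethoxyethyl)-4-hydroxy-6-methylidene-4,5,6,7-tetrahydro-2-benzofuran-1(3H)-one; 13 5-bromo-2-methylpent-2-ene
Product: 14 (4R,6S,7R)-7-(2,2-dimethoxyethyl)-4-hydroxy-6-methyl-6-(4-methylpent-3-en-1-yl)-4,5,6,7-tetrahydro-2-benzofuran-1(3H)-one
Conditions: 13, 4CzIPN (cat.), Co(salen) (cat.), NiBr2(dme) (cat.), 4,4′-di-tert-butyl-2,2′-bipyridine, Hantzsch ester, Na2CO3, DMA, blue LEDs (450 nm), rt
Reagents that add atoms: 5-bromo-2-methylpent-2-ene (13), CC(C)=CCCBr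
Why: Proposed new method: a light-driven Markovnikov hydroalkylation in which the photoreduced cobalt salen complex is protonated to a trivalent cobalt hydride that transfers a hydrogen atom to the exocyclic CH2, and the tertiary C6 radical is captured by an alkylnickel species formed from 13 and reductively eliminates to the quaternary carbon, the homoprenyl group entering anti to the pseudoaxial C7 arm (6S); the closest known chemistry is the silane-driven manganese/nickel or iron/nickel dual-catalytic hydroalkylation of 1,1-disubstituted alkenes with alkyl halides, combined with photoredox cobalt-hydride hydrofunctionalisation.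

Step 8
Reactants: 14 (4R,6S,7R)-7-(2,2-dimethoxyethyl)-4-hydroxy-6-methyl-6-(4-methylpent-3-en-1-yl)-4,5,6,7-tetrahydro-2-benzofuran-1(3H)-one
Product: 15 (4R,6S,7R)-4-{[tert-butyl(dimethyl)silyl]oxy}-7-(2,2-dimethoxyethyl)-6-methyl-6-(4-methylpent-3-en-1-yl)-4,5,6,7-tetrahydro-2-benzofuran-1(3H)-one
Conditions: t-BuMe2SiOTf, 2,6-lutidine, CH2Cl2, −78 °C
Reagents that add atoms: tert-butyldimethylsilyl trifluoromethanesulfonate, CC(C)(C)[Si](C)(C)OS(=O)(=O)C(F)(F)F
Why: Silyl triflate silylation protects the hindered secondary alcohol so that it is not acylated in step 12.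

Step 9
Reactants: 15 (4R,6S,7R)-4-{[tert-butyl(dimethyl)silyl]oxy}-7-(2,2-dimethoxyethyl)-6-methyl-6-(4-methylpent-3-en-1-yl)-4,5,6,7-tetrahydro-2-benzofuran-1(3H)-one
Product: 16 (4R,6S,7R)-4-{[tert-butyl(dimethyl)silyl]oxy}-7-(2,2-dimethoxyethyl)-6-methyl-6-(4-methylpent-3-en-1-yl)-1,3,4,5,6,7-hexahydro-2-benzofuran-1-ol (both C1 epimers)
Conditions: i-Bu2AlH, CH2Cl2, −78 °C
Reagents that add atoms: none
Why: Half-reduction of the butenolide by i-Bu2AlH stops at the lactol because the tetrahedral aluminate is stable at −78 °C.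

Step 10
Reactants: 16 the lactol from step 9; 17 1-(triphenyl-λ5-phosphanylidene)propan-2-one
Product: 19 1-[(1S,4R,6S,7R)-4-{[tert-butyl(dimethyl)silyl]oxy}-7-(2,2-dimethoxyethyl)-6-methyl-6-(4-methylpent-3-en-1-yl)-1,3,4,5,6,7-hexahydro-2-benzofuran-1-yl]propan-2-one, via open hydroxy dienone 18 (not isolated)
Conditions: 17, PhMe, 80 °C; then DBU (cat.), rt
Reagents that add atoms: 1-(triphenyl-λ5-phosphanylidene)propan-2-one (17), CC(=O)C=P(c1ccccc1)(c1ccccc1)c1ccccc1
Why: Wittig olefination of the open hydroxy-enal form gives the (E)-dienone, which closes by reversible 5-exo oxa-Michael addition, and equilibration places the acetonyl group trans to the pseudoaxial C7 arm to avoid a syn-1,3 clash (1S).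

Step 11
Reactants: 19 the acetonyl dihydrofuran acetal from step 10
Product: 20 2-[(1S,4R,6S,7R)-4-{[tert-butyl(dimethyl)silyl]oxy}-6-methyl-6-(4-methylpent-3-en-1-yl)-1-(2-oxopropyl)-1,3,4,5,6,7-hexahydro-2-benzofuran-7-yl]acetaldehyde
Conditions: PPTS, acetone–H2O, 50 °C
Reagents that add atoms: water, O
Why: Mild acid-catalysed hydrolysis cleaves the acyclic dimethyl acetal while the secondary silyl ether and the β-alkoxy ketone survive.

Step 12
Reactants: 20 the aldehyde from step 11; 21 3-methylbut-2-enoic anhydride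
Product: 22 (E)-2-[(1S,4R,6S,7R)-4-{[tert-butyl(dimethyl)silyl]oxy}-6-methyl-6-(4-methylpent-3-en-1-yl)-1-(2-oxopropyl)-1,3,4,5,6,7-hexahydro-2-benzofuran-7-yl]ethenyl 3-methylbut-2-enoate
Conditions: 21, Et3N, DMAP (cat.), PhMe, 60 °C
Reagents that add atoms: 3-methylbut-2-enoic anhydride (21), CC(C)=CC(=O)OC(=O)C=C(C)C
Why: Amine/DMAP-mediated O-acylation of the aldehyde enol (enol esterification) favours the more acidic aldehyde α-CH2 over the methyl ketone, and reversible acyl transfer favours the less hindered (E)-enol ester.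

Step 13
Reactants: 22 the silyl-protected enol ester from step 12
Product: 23 neovibsanin I, (E)-2-[(1S,4R,6S,7R)-4-hydroxy-6-methyl-6-(4-methylpent-3-en-1-yl)-1-(2-oxopropyl)-1,3,4,5,6,7-hexahydro-2-benzofuran-7-yl]ethenyl 3-methylbut-2-enoate
Conditions: HF·pyridine, THF, 0 °C to rt
Reagents that add atoms: none
Why: Fluoride-mediated desilylation under buffered acidic conditions leaves the enol ester, the β-alkoxy ketone and the allylic ether intact.

**Compound list**

1 | (5S)-2-methyl-5-(prop-1-en-2-yl)cyclohex-2-en-1-one, (S)-carvone | CC1=CC[C@@H](CC1=O)C(C)=C | starting material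
2 | (1S,4S,6S)-1-methyl-4-(prop-1-en-2-yl)-7-oxabicyclo[4.1.0]heptan-2-one | C[C@]12O[C@H]1C[C@@H](CC2=O)C(C)=C | intermediate
3 | (3S)-5-oxo-3-(prop-1-en-2-yl)pentanoic acid | OC(=O)C[C@H](CC=O)C(C)=C | intermediate (not isolated)
4 | methyl (3S)-5,5-dimethoxy-3-(prop-1-en-2-yl)pentanoate | COC(=O)C[C@H](CC(OC)OC)C(C)=C | intermediate
5 | 2,2-dimethyl-1,3-dioxan-5-one | CC1(C)OCC(=O)CO1 | starting material
6 | methyl (3S)-2-(5-hydroxy-2,2-dimethyl-1,3-dioxan-5-yl)-5,5-dimethoxy-3-(prop-1-en-2-yl)pentanoate (C2 epimers) | COC(=O)C([C@H](CC(OC)OC)C(C)=C)C1(O)COC(C)(C)OC1 | intermediate (not isolated)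
7 | methyl (3S)-2-[2,2-dimethyl-5-(methylsulfonyloxy)-1,3-dioxan-5-yl]-5,5-dimethoxy-3-(prop-1-en-2-yl)pentanoate (C2 epimers) | COC(=O)C([C@H](CC(OC)OC)C(C)=C)C1(OS(C)(=O)=O)COC(C)(C)OC1 | intermediate (not isolated)
8 | methyl (3R)-2-(2,2-dimethyl-1,3-dioxan-5-ylidene)-5,5-dimethoxy-3-(prop-1-en-2-yl)pentanoate | COC(=O)C(=C1COC(C)(C)OC1)[C@H](CC(OC)OC)C(C)=C | intermediate
9 | methyl (3R)-2-(1,3-dihydroxypropan-2-ylidene)-5,5-dimethoxy-3-(prop-1-en-2-yl)pentanoate | COC(=O)C(=C(CO)CO)[C@H](CC(OC)OC)C(C)=C | intermediate (not isolated)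
10 | 3-[(3R)-1,1-dimethoxy-4-methylpent-4-en-3-yl]-4-(hydroxymethyl)furan-2(5H)-one | OCC1=C(C(=O)OC1)[C@H](CC(OC)OC)C(C)=C | intermediate
11 | 4-[(3R)-1,1-dimethoxy-4-methylpent-4-en-3-yl]-5-oxo-2,5-dihydrofuran-3-carbaldehyde | O=CC1=C(C(=O)OC1)[C@H](CC(OC)OC)C(C)=C | intermediate
12 | (4R,7R)-7-(2,2-dimethoxyethyl)-4-hydroxy-6-methylidene-4,5,6,7-tetrahydro-2-benzofuran-1(3H)-one | O=C1OCC2=C1[C@H](CC(OC)OC)C(=C)C[C@H]2O | intermediate
13 | 5-bromo-2-methylpent-2-ene | CC(C)=CCCBr | starting material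
14 | (4R,6S,7R)-7-(2,2-dimethoxyethyl)-4-hydroxy-6-methyl-6-(4-methylpent-3-en-1-yl)-4,5,6,7-tetrahydro-2-benzofuran-1(3H)-one | O=C1OCC2=C1[C@H](CC(OC)OC)[C@@](C)(CCC=C(C)C)C[C@H]2O | intermediate
15 | (4R,6S,7R)-4-{[tert-butyl(dimethyl)silyl]oxy}-7-(2,2-dimethoxyethyl)-6-methyl-6-(4-methylpent-3-en-1-yl)-4,5,6,7-tetrahydro-2-benzofuran-1(3H)-one | O=C1OCC2=C1[C@H](CC(OC)OC)[C@@](C)(CCC=C(C)C)C[C@H]2O[Si](C)(C)C(C)(C)C | intermediate
16 | (4R,6S,7R)-4-{[tert-butyl(dimethyl)silyl]oxy}-7-(2,2-dimethoxyethyl)-6-methyl-6-(4-methylpent-3-en-1-yl)-1,3,4,5,6,7-hexahydro-2-benzofuran-1-ol (both C1 epimers) | OC1OCC2=C1[C@H](CC(OC)OC)[C@@](C)(CCC=C(C)C)C[C@H]2O[Si](C)(C)C(C)(C)C | intermediate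
17 | 1-(triphenyl-λ5-phosphanylidene)propan-2-one | CC(=O)C=P(c1ccccc1)(c1ccccc1)c1ccccc1 | starting material
18 | (3E)-4-[(3R,5S,6R)-3-{[tert-butyl(dimethyl)silyl]oxy}-6-(2,2-dimethoxyethyl)-2-(hydroxymethyl)-5-methyl-5-(4-methylpent-3-en-1-yl)cyclohex-1-en-1-yl]but-3-en-2-one | OCC1=C(/C=C/C(C)=O)[C@H](CC(OC)OC)[C@@](C)(CCC=C(C)C)C[C@H]1O[Si](C)(C)C(C)(C)C | intermediate (not isolated)
19 | 1-[(1S,4R,6S,7R)-4-{[tert-butyl(dimethyl)silyl]oxy}-7-(2,2-dimethoxyethyl)-6-methyl-6-(4-methylpent-3-en-1-yl)-1,3,4,5,6,7-hexahydro-2-benzofuran-1-yl]propan-2-one | CC(=O)C[C@@H]1OCC2=C1[C@H](CC(OC)OC)[C@@](C)(CCC=C(C)C)C[C@H]2O[Si](C)(C)C(C)(C)C | intermediate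
20 | 2-[(1S,4R,6S,7R)-4-{[tert-butyl(dimethyl)silyl]oxy}-6-methyl-6-(4-methylpent-3-en-1-yl)-1-(2-oxopropyl)-1,3,4,5,6,7-hexahydro-2-benzofuran-7-yl]acetaldehyde | CC(=O)C[C@@H]1OCC2=C1[C@H](CC=O)[C@@](C)(CCC=C(C)C)C[C@H]2O[Si](C)(C)C(C)(C)C | intermediate
21 | 3-methylbut-2-enoic anhydride | CC(C)=CC(=O)OC(=O)C=C(C)C | starting material
22 | (E)-2-[(1S,4R,6S,7R)-4-{[tert-butyl(dimethyl)silyl]oxy}-6-methyl-6-(4-methylpent-3-en-1-yl)-1-(2-oxopropyl)-1,3,4,5,6,7-hexahydro-2-benzofuran-7-yl]ethenyl 3-methylbut-2-enoate | CC(=O)C[C@@H]1OCC2=C1[C@H](/C=C/OC(=O)C=C(C)C)[C@@](C)(CCC=C(C)C)C[C@H]2O[Si](C)(C)C(C)(C)C | intermediate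
23 | neovibsanin I, (E)-2-[(1S,4R,6S,7R)-4-hydroxy-6-methyl-6-(4-methylpent-3-en-1-yl)-1-(2-oxopropyl)-1,3,4,5,6,7-hexahydro-2-benzofuran-7-yl]ethenyl 3-methylbut-2-enoate | CC(=O)C[C@@H]1OCC2=C1[C@H](/C=C/OC(=O)C=C(C)C)[C@@](C)(CCC=C(C)C)C[C@H]2O | target

**Step count and risks**

Total step count: 13. Longest linear sequence: 13 steps, from (S)-carvone.

The three steps most likely to fail:

Step 6 (carbonyl-ene closure). The Lewis acid may engage the dimethyl acetal, and the C4 configuration rests on a transition-state argument.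

Step 7 (the new photochemical hydroalkylation). Reversible hydrogen-atom transfer could isomerise the exocyclic alkene or erode C7, capture of the tertiary radical by nickel may be slow, and the bromide may simply be reduced. The fallback uses known chemistry, sets out from 12 and comes back at 14. Hydrogen-atom-transfer Giese addition of the exocyclic alkene to acrolein (Fe(acac)3 cat., PhSiH3, EtOH/ethylene glycol, 60 °C) again attacks anti to the C7 arm and gives 3-[(4R,6S,7R)-7-(2,2-dimethoxyethyl)-4-hydroxy-6-methyl-1-oxo-1,3,4,5,6,7-hexahydro-2-benzofuran-6-yl]propanal F1. Wittig olefination with the ylide from isopropyltriphenylphosphonium iodide and n-BuLi (THF, −78 °C to rt) then builds the trisubstituted alkene and gives 14.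

Step 12 (enol esterification). The methyl ketone may compete, base may trigger retro-oxa-Michael opening, and the E/Z ratio may be poor. The fallback sets out from 16 and comes back at 22, so that the ketone is only unveiled after the enol ester is in place.
- Allylmagnesium bromide (THF, −78 to 0 °C) opens lactol 16 to 1-[(3R,5S,6R)-3-{[tert-butyl(dimethyl)silyl]oxy}-6-(2,2-dimethoxyethyl)-2-(hydroxymethyl)-5-methyl-5-(4-methylpent-3-en-1-yl)cyclohex-1-en-1-yl]but-3-en-1-ol F2.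
- TsOH (cat.) in wet acetone closes the dihydrofuran through the allylic cation, trans to the C7 arm, and hydrolyses the acetal to 2-[(1S,4R,6S,7R)-4-{[tert-butyl(dimethyl)silyl]oxy}-6-methyl-6-(4-methylpent-3-en-1-yl)-1-(prop-2-en-1-yl)-1,3,4,5,6,7-hexahydro-2-benzofuran-7-yl]acetaldehyde F3.
- Acylation with 21 under the conditions of step 12, now with no ketone present, gives (E)-2-[(1S,4R,6S,7R)-4-{[tert-butyl(dimethyl)silyl]oxy}-6-methyl-6-(4-methylpent-3-en-1-yl)-1-(prop-2-en-1-yl)-1,3,4,5,6,7-hexahydro-2-benzofuran-7-yl]ethenyl 3-methylbut-2-enoate F4.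
- Tsuji–Wacker oxidation of the terminal allyl group (PdCl2, CuCl, O2, DMF–H2O) gives 22.

**Further compounds**

F1 | step 7 | 3-[(4R,6S,7R)-7-(2,2-dimethoxyethyl)-4-hydroxy-6-methyl-1-oxo-1,3,4,5,6,7-hexahydro-2-benzofuran-6-yl]propanal | O=C1OCC2=C1[C@H](CC(OC)OC)[C@@](C)(CCC=O)C[C@H]2O
F2 | step 12 | 1-[(3R,5S,6R)-3-{[tert-butyl(dimethyl)silyl]oxy}-6-(2,2-dimethoxyethyl)-2-(hydroxymethyl)-5-methyl-5-(4-methylpent-3-en-1-yl)cyclohex-1-en-1-yl]but-3-en-1-ol (carbinol epimers) | OCC1=C(C(O)CC=C)[C@H](CC(OC)OC)[C@@](C)(CCC=C(C)C)C[C@H]1O[Si](C)(C)C(C)(C)C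
F3 | step 12 | 2-[(1S,4R,6S,7R)-4-{[tert-butyl(dimethyl)silyl]oxy}-6-methyl-6-(4-methylpent-3-en-1-yl)-1-(prop-2-en-1-yl)-1,3,4,5,6,7-hexahydro-2-benzofuran-7-yl]acetaldehyde | C=CC[C@@H]1OCC2=C1[C@H](CC=O)[C@@](C)(CCC=C(C)C)C[C@H]2O[Si](C)(C)C(C)(C)C
F4 | step 12 | (E)-2-[(1S,4R,6S,7R)-4-{[tert-butyl(dimethyl)silyl]oxy}-6-methyl-6-(4-methylpent-3-en-1-yl)-1-(prop-2-en-1-yl)-1,3,4,5,6,7-hexahydro-2-benzofuran-7-yl]ethenyl 3-methylbut-2-enoate | C=CC[C@@H]1OCC2=C1[C@H](/C=C/OC(=O)C=C(C)C)[C@@](C)(CCC=C(C)C)C[C@H]2O[Si](C)(C)C(C)(C)C
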